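**Retrosynthetic overview**

1. The target is cut at the benzylic CH2–O bond of the ester (after removal of two MOM groups) into the ring B acid 8 (3-formyl-2,4-dihydroxy-6-methylbenzoic acid) and the ring A benzylic bromide 12. Joining them by carboxylate alkylation avoids a free 2-(hydroxymethyl)benzoate, which would lactonise to a phthalide.
2. The strategy rests on ring B (C1 carboxyl, C2 OH, C3 CHO, C4 OH, C5 H, C6 CH3) in its 5,6-dihydro form. This is a cyclohexane-1,3-dione in which C3 is the only CH2 flanked by both ring carbonyls (C2 and C4), so the formyl carbon is placed there without C3/C5 ambiguity, and DDQ then aromatises the ring.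
3. Dihydro ring B is disconnected into tert-butyl acetoacetate and ethyl crotonate: a Michael addition forms C1–C6 and a Claisen closure forms C3–C4.
4. Ring A is bought as the arene (methyl 2,4-dihydroxy-3,6-dimethylbenzoate) and only functionalised at its 6-methyl group (MOM protection, lateral lithiation, bromination).
5. Ring order: ring B is the only ring constructed (step 1) and is aromatised in step 4; ring A is never built.

Key step: step 1

Remark on the chemistry: the target is achiral. Compounds 4–6 are largely enolised and are drawn in one tautomeric form. The push–pull exocyclic C=C of 5 is drawn without geometry because it rotates freely. The racemic stereocentres of 3–6 are erased in step 4.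

**Route**

Step 1
Reactants: 1 tert-butyl acetoacetate; 2 ethyl (E)-crotonate
Product: 4 tert-butyl trans-6-methyl-2,4-dioxocyclohexane-1-carboxylate (racemic), via open-chain Michael adduct 3 (not isolated)
Conditions: KOtBu (1.05 equiv), tBuOH, reflux; then cold 1 M HCl to pH 3
Reagents that add atoms: none
Why: KOtBu deprotonates the doubly activated C2 methylene of 1, and this enolate adds in Michael fashion to the β-carbon of 2 (ring B bond C1–C6) to give adduct 3; proton transfer then gives the methyl ketone enolate, which attacks the ethyl ester carbonyl in an intramolecular Claisen (Dieckmann-type) condensation, forming bond C3–C4 and expelling ethoxide. The closest known reaction type is the classical Michael–Dieckmann annulation of acetoacetic esters with crotonates that gives dihydroorsellinates. Ring B closes in a 6-(enolendo)-exo-trig mode, the ester carbonyl being the exocyclic trigonal centre. The C1 and C6 stereocentres form as a racemate; C1 lies between two carbonyl groups and should equilibrate under the basic conditions to the trans (diequatorial) arrangement, and both centres are erased in step 4. The regioselectivity needed (acetoacetate C2 makes the Michael bond, the methyl carbon makes the Claisen bond) is secured by the acidity difference of the two sites under one equivalent of base, by the fact that a Claisen closure from C2 would give a four-membered ring, and by the final deprotonation of the product dione, which drives the sequence; the tert-butyl ester resists the liberated ethoxide.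

Step 2
Reactants: 4 tert-butyl trans-6-methyl-2,4-dioxocyclohexane-1-carboxylate
Product: 5 tert-butyl trans-3-[(dimethylamino)methylidene]-6-methyl-2,4-dioxocyclohexane-1-carboxylate (racemic)
Conditions: Me2NCH(OMe)2 (1.2 equiv), CH2Cl2, 0 °C to rt
Reagents that add atoms: N,N-dimethylformamide dimethyl acetal, COC(OC)N(C)C
Why: Aminomethylenation of a cyclohexane-1,3-dione by a formamide acetal should occur only at C3, the sole CH2 between two carbonyls, since C1 carries one hydrogen and cannot end as an enaminone and C5 is activated by one carbonyl only.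

Step 3
Reactants: 5 tert-butyl trans-3-[(dimethylamino)methylidene]-6-methyl-2,4-dioxocyclohexane-1-carboxylate
Product: 6 tert-butyl trans-3-formyl-4-hydroxy-6-methyl-2-oxocyclohex-3-ene-1-carboxylate (racemic; enol form of the 3-formyl-2,4-dione)
Conditions: 1 M aq HCl, THF, rt
Reagents that add atoms: water, O
Why: Acid-promoted addition–elimination hydrolysis of the vinylogous amide (enaminone hydrolysis) should release dimethylamine as its salt and give the stable, fully enolised 2-formyl-1,3-dione, while dilute acid at room temperature should spare the tert-butyl ester.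

Step 4
Reactants: 6 tert-butyl trans-3-formyl-4-hydroxy-6-methyl-2-oxocyclohex-3-ene-1-carboxylate
Product: 7 tert-butyl 3-formyl-2,4-dihydroxy-6-methylbenzoate
Conditions: DDQ (1.1 equiv), 1,4-dioxane, 80 °C
Reagents that add atoms: none
Why: DDQ dehydrogenation of a 2-acylcyclohexane-1,3-dione to a 2-acylresorcinol: hydride abstraction from C6–H (allylic to the C1=C2 β-keto ester enol), loss of a C5 proton and enolisation should give the arene, the aldehyde and tert-butyl ester being inert to the quinone.

Step 5
Reactants: 7 tert-butyl 3-formyl-2,4-dihydroxy-6-methylbenzoate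
Product: 8 3-formyl-2,4-dihydroxy-6-methylbenzoic acid (haematommic acid)
Conditions: TFA/CH2Cl2 (1:4), 0 °C to rt
Reagents that add atoms: none
Why: Acidolysis of the tert-butyl ester by alkyl–oxygen cleavage releases isobutene, and the low temperature together with the electron-withdrawing formyl group should hold back decarboxylation of the acid.

Step 6
Reactants: 9 methyl 2,4-dihydroxy-3,6-dimethylbenzoate
Product: 10 methyl 2,4-bis(methoxymethoxy)-3,6-dimethylbenzoate
Conditions: NaH (2.5 equiv), MOMCl (2.5 equiv), DMF, 0 °C to rt
Reagents that add atoms: chloromethyl methyl ether, COCCl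
Why: Williamson-type O-alkylation of both phenoxides, NaH being strong enough to free the hydrogen-bonded 2-OH; MOM ethers tolerate the amide base of step 7 and the bicarbonate of step 8 and are later removed by acid, which leaves the benzylic ester intact.

Step 7
Reactants: 10 methyl 2,4-bis(methoxymethoxy)-3,6-dimethylbenzoate
Product: 12 methyl 6-(bromomethyl)-2,4-bis(methoxymethoxy)-3-methylbenzoate, via benzylic lithium species 11 (not isolated)
Conditions: LiN(iPr)2 (1.1 equiv), THF, −78 °C; then cannulated into BrCl2C–CCl2Br (1.5 equiv), THF, −78 °C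
Reagents that add atoms: 1,2-dibromo-1,1,2,2-tetrachloroethane, BrC(Cl)(Cl)C(Cl)(Cl)Br
Why: Lateral lithiation of an ortho-toluate ester: only the 6-methyl group is conjugated with the ester and is deprotonated, and the benzylic anion then takes electrophilic bromine from the polyhaloethane with loss of tetrachloroethene, inverse addition into excess reagent limiting Wurtz-type coupling.

Step 8
Reactants: 8 3-formyl-2,4-dihydroxy-6-methylbenzoic acid; 12 methyl 6-(bromomethyl)-2,4-bis(methoxymethoxy)-3-methylbenzoate
Product: 13 methyl 6-{[(3-formyl-2,4-dihydroxy-6-methylbenzoyl)oxy]methyl}-2,4-bis(methoxymethoxy)-3-methylbenzoate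
Conditions: KHCO3 (1.1 equiv), DMF, rt
Reagents that add atoms: none
Why: SN2 alkylation of a carboxylate by a benzylic bromide: bicarbonate deprotonates only the carboxylic acid, so the phenols of ring B stay protonated and unalkylated.

Step 9
Reactants: 13 methyl 6-{[(3-formyl-2,4-dihydroxy-6-methylbenzoyl)oxy]methyl}-2,4-bis(methoxymethoxy)-3-methylbenzoate
Product: 14 methyl 6-{[(3-formyl-2,4-dihydroxy-6-methylbenzoyl)oxy]methyl}-2,4-dihydroxy-3-methylbenzoate (target)
Conditions: HCl (1.25 M in MeOH), THF, rt
Reagents that add atoms: none
Why: Acid-catalysed acetal exchange transfers both methoxymethyl groups to methanol; the two hindered, hydrogen-bonded salicylate esters should survive, and the benzylic ester cannot ionise because both ring A hydroxyls are meta to the benzylic carbon.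

**Compound list**

1 | tert-butyl acetoacetate | CC(=O)CC(=O)OC(C)(C)C | starting material
2 | ethyl (E)-crotonate | C/C=C/C(=O)OCC | starting material
3 | 1-tert-butyl 5-ethyl 2-acetyl-3-methylpentanedioate (open-chain Michael adduct, racemic mixture of diastereomers, present as its potassium enolate) | CCOC(=O)CC(C)C(C(C)=O)C(=O)OC(C)(C)C | intermediate
4 | tert-butyl trans-6-methyl-2,4-dioxocyclohexane-1-carboxylate (racemic, 1R,6S enantiomer drawn) | CC(C)(C)OC(=O)[C@@H]1[C@@H](C)CC(=O)CC1=O | intermediate
5 | tert-butyl trans-3-[(dimethylamino)methylidene]-6-methyl-2,4-dioxocyclohexane-1-carboxylate (racemic) | CC(C)(C)OC(=O)[C@@H]1[C@@H](C)CC(=O)C(=CN(C)C)C1=O | intermediate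
6 | tert-butyl trans-3-formyl-4-hydroxy-6-methyl-2-oxocyclohex-3-ene-1-carboxylate (racemic, enol of the 3-formyl-2,4-dione) | CC(C)(C)OC(=O)[C@@H]1[C@@H](C)CC(O)=C(C=O)C1=O | intermediate
7 | tert-butyl 3-formyl-2,4-dihydroxy-6-methylbenzoate | CC(C)(C)OC(=O)c1c(C)cc(O)c(C=O)c1O | intermediate
8 | 3-formyl-2,4-dihydroxy-6-methylbenzoic acid | OC(=O)c1c(C)cc(O)c(C=O)c1O | intermediate
9 | methyl 2,4-dihydroxy-3,6-dimethylbenzoate | COC(=O)c1c(C)cc(O)c(C)c1O | starting material
10 | methyl 2,4-bis(methoxymethoxy)-3,6-dimethylbenzoate | COC(=O)c1c(C)cc(OCOC)c(C)c1OCOC | intermediate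
11 | methyl 6-(lithiomethyl)-2,4-bis(methoxymethoxy)-3-methylbenzoate | COC(=O)c1c(C[Li])cc(OCOC)c(C)c1OCOC | intermediate
12 | methyl 6-(bromomethyl)-2,4-bis(methoxymethoxy)-3-methylbenzoate | COC(=O)c1c(CBr)cc(OCOC)c(C)c1OCOC | intermediate
13 | methyl 6-{[(3-formyl-2,4-dihydroxy-6-methylbenzoyl)oxy]methyl}-2,4-bis(methoxymethoxy)-3-methylbenzoate | COC(=O)c1c(COC(=O)c2c(C)cc(O)c(C=O)c2O)cc(OCOC)c(C)c1OCOC | intermediate
14 | methyl 6-{[(3-formyl-2,4-dihydroxy-6-methylbenzoyl)oxy]methyl}-2,4-dihydroxy-3-methylbenzoate | COC(=O)c1c(COC(=O)c2c(C)cc(O)c(C=O)c2O)cc(O)c(C)c1O | target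

**Step count**

Total: 9 steps. Longest linear sequence: 7 steps (steps 1, 2, 3, 4, 5, 8, 9); the ring A branch (steps 6 and 7) joins at step 8.

**Steps most likely to fail**

Step 4 (DDQ aromatisation). The electron-poor, fully enolised triketone may resist hydride abstraction, and forcing conditions may cause loss of the tert-butyl group with decarboxylation, or deformylation. The fallback sets out from enaminone 5 (so it also replaces step 3) and comes back to the route at 7. C1 of 5 is deprotonated with LiN(SiMe3)2 in THF at −78 °C and selenenylated with PhSeBr on the face anti to the C6 methyl group, giving tert-butyl 3-[(dimethylamino)methylidene]-6-methyl-2,4-dioxo-1-(phenylselanyl)cyclohexane-1-carboxylate F1. H2O2 in CH2Cl2/pyridine at 0 °C should oxidise it to the selenoxide tert-butyl 3-[(dimethylamino)methylidene]-6-methyl-2,4-dioxo-1-(phenylseleninyl)cyclohexane-1-carboxylate F2. Syn-elimination of F2 with the cis C6–H and enolisation at C4 should give tert-butyl 5-[(dimethylamino)methylidene]-4-hydroxy-2-methyl-6-oxocyclohexa-1,3-diene-1-carboxylate F3, the vinylogous-amide tautomer of the aromatic iminium phenolate. Brief treatment with 1 M aqueous HCl in THF should hydrolyse F3 to 7.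

Step 7 (lateral lithiation and bromination). The benzylic lithium species may couple with freshly formed bromide, proton transfer may lead to over-bromination, or ring lithiation ortho to a MOM ether may compete. The fallback sets out from 10 and comes back at 12. Lithio species 11, generated as in step 7, is hydroxylated at −78 °C with 2-(phenylsulfonyl)-3-phenyloxaziridine; on warming, the oxygenated carbon should close onto the neighbouring methyl ester to give 5,7-bis(methoxymethoxy)-6-methylisobenzofuran-1(3H)-one F4. KOH in aqueous MeOH opens the lactone to potassium 6-(hydroxymethyl)-2,4-bis(methoxymethoxy)-3-methylbenzoate F5. After evaporation, MeI in DMF alkylates the carboxylate to methyl 6-(hydroxymethyl)-2,4-bis(methoxymethoxy)-3-methylbenzoate F6, which is kept neutral and cold to prevent relactonisation. An Appel reaction (CBr4, PPh3, CH2Cl2, 0 °C) then converts F6 into 12.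

Step 5 (tert-butyl ester cleavage). Ipso-protonation may cause decarboxylation of the electron-rich acid, or the released tert-butyl cation may alkylate C5 of the ring. The fallback sets out from 7 and comes back at 13. Acetylation (Ac2O, Et3N, catalytic DMAP, CH2Cl2) should give tert-butyl 2,4-diacetoxy-3-formyl-6-methylbenzoate F7, whose ring is too electron-poor for either side reaction. TFA/CH2Cl2 then gives 2,4-diacetoxy-3-formyl-6-methylbenzoic acid F8. Alkylation of F8 with bromide 12 (KHCO3, DMF, rt) gives methyl 6-{[(2,4-diacetoxy-3-formyl-6-methylbenzoyl)oxy]methyl}-2,4-bis(methoxymethoxy)-3-methylbenzoate F9. K2CO3 (catalytic) in MeOH at 0 °C should remove the two aryl acetates much faster than it attacks the hindered benzoate esters, giving 13.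

**Further compounds**

F1 | step 4 | tert-butyl 3-[(dimethylamino)methylidene]-6-methyl-2,4-dioxo-1-(phenylselanyl)cyclohexane-1-carboxylate (racemic, SePh trans to the C6 methyl) | CC(C)(C)OC(=O)[C@@]1([Se]c2ccccc2)[C@@H](C)CC(=O)C(=CN(C)C)C1=O
F2 | step 4 | tert-butyl 3-[(dimethylamino)methylidene]-6-methyl-2,4-dioxo-1-(phenylseleninyl)cyclohexane-1-carboxylate (racemic, selenoxide) | CC(C)(C)OC(=O)[C@@]1([Se](=O)c2ccccc2)[C@@H](C)CC(=O)C(=CN(C)C)C1=O
F3 | step 4 | tert-butyl 5-[(dimethylamino)methylidene]-4-hydroxy-2-methyl-6-oxocyclohexa-1,3-diene-1-carboxylate | CC(C)(C)OC(=O)C1=C(C)C=C(O)C(=CN(C)C)C1=O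
F4 | step 7 | 5,7-bis(methoxymethoxy)-6-methylisobenzofuran-1(3H)-one | O=C1OCc2cc(OCOC)c(C)c(OCOC)c12
F5 | step 7 | potassium 6-(hydroxymethyl)-2,4-bis(methoxymethoxy)-3-methylbenzoate | [K+].[O-]C(=O)c1c(CO)cc(OCOC)c(C)c1OCOC
F6 | step 7 | methyl 6-(hydroxymethyl)-2,4-bis(methoxymethoxy)-3-methylbenzoate | COC(=O)c1c(CO)cc(OCOC)c(C)c1OCOC
F7 | step 5 | tert-butyl 2,4-diacetoxy-3-formyl-6-methylbenzoate | CC(C)(C)OC(=O)c1c(C)cc(OC(C)=O)c(C=O)c1OC(C)=O
F8 | step 5 | 2,4-diacetoxy-3-formyl-6-methylbenzoic acid | OC(=O)c1c(C)cc(OC(C)=O)c(C=O)c1OC(C)=O
F9 | step 5 | methyl 6-{[(2,4-diacetoxy-3-formyl-6-methylbenzoyl)oxy]methyl}-2,4-bis(methoxymethoxy)-3-methylbenzoate | COC(=O)c1c(COC(=O)c2c(C)cc(OC(C)=O)c(C=O)c2OC(C)=O)cc(OCOC)c(C)c1OCOC
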